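**Plan**

Numbering: ring C1 (ketone), C2=C3 (both carry OMe), C4 (carbinol), C5 (side chain), C6 (methyl); chain C1'–C12' outward. The feature used is that the cis-dimethoxy alkene C2=C3 lies between the two oxygen-bearing carbons C1 and C4, so it can enter as a cis-1,2-dimethoxyethene-1,2-diyl dianion equivalent that joins two carbonyl carbons; one carbanion comes from C–H lithiation next to oxygen, the other is released from a C–Si bond by 1,4-silyl shift.
Cuts: C1–C2 and C3–C4 (the ring, in one step); C5–C1' (lactone enolate alkylation); C1'–C2' and C3'–CH3 (carboalumination/formaldehyde); C4'–C5' (propargyl dianion alkylation); C8'–C9' (vinylogous aldol).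
Forward: the C5'–C12' piece is made by a catalytic asymmetric vinylogous Mukaiyama aldol and extended to the C1' allylic bromide; this alkylates (R)-4-methyldihydrofuran-2(3H)-one, which supplies C4, C5, C6, the C6 methyl and C1. Lactone opening gives the C4 N-methoxy-N-methylamide and the C1 aldehyde, and the annulation then closes the only ring.
After the ring: C4 ketone reduction, exchange of the C1/C4 oxidation levels and desilylation.
Stereochemistry: C6 from the lactone; C5 by alkylation anti to the C6 methyl; C4 by hydride attack on the ring ketone anti to the C5 chain; C9' by catalyst control in the aldol; alkene geometries from E-selective SeO2 oxidation, the E-selective aldol and syn-carboalumination. The C1 carbinol is transient.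

Key step: step 17

Assumption: (R)-4-methyldihydrofuran-2(3H)-one and isomerically pure cis-1,2-dimethoxyethene are taken as purchasable; 31 is drawn as the Felkin–Anh C1 epimer, and both C1 epimers converge in step 21.

(TBS = tert-butyldimethylsilyl, TMS = trimethylsilyl; ring compounds are named with the ring numbering above.)

**Route**

Step 1
Reactants: 1 prenyl acetate
Product: 2 (E)-4-hydroxy-3-methylbut-2-en-1-yl acetate
Conditions: SeO2 (cat.), t-BuOOH, salicylic acid (cat.), CH2Cl2, rt
Reagents that add atoms: tert-butyl hydroperoxide, CC(C)(C)OO (source of the new oxygen, relayed by catalytic selenium dioxide, O=[Se]=O)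
Why: Riley-type SeO2 allylic oxidation (ene reaction, then 2,3-shift) should take place at the E-methyl group of the trisubstituted alkene, which fixes the E geometry of the later C10'=C11' bond.

Step 2
Reactants: 2 (E)-4-hydroxy-3-methylbut-2-en-1-yl acetate
Product: 3 (E)-4-(TBS-oxy)-3-methylbut-2-en-1-yl acetate
Conditions: TBSCl, imidazole, DMF, rt
Reagents that add atoms: tert-butyldimethylsilyl chloride, CC(C)(C)[Si](C)(C)Cl
Why: Standard silylation of a primary allylic alcohol installs the future C12' protecting group.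

Step 3
Reactants: 3 (E)-4-(TBS-oxy)-3-methylbut-2-en-1-yl acetate
Product: 4 (E)-4-(TBS-oxy)-3-methylbut-2-en-1-ol
Conditions: K2CO3 (cat.), MeOH, 0 °C
Reagents that add atoms: none
Why: Base-catalysed transesterification should remove the acetate while the silyl ether stays.

Step 4
Reactants: 4 (E)-4-(TBS-oxy)-3-methylbut-2-en-1-ol
Product: 5 (E)-4-(TBS-oxy)-3-methylbut-2-enal
Conditions: MnO2, CH2Cl2, rt
Reagents that add atoms: none
Why: Allylic oxidation with MnO2 should give the enal under neutral conditions without E/Z isomerisation.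

Step 5
Reactants: 6 methyl 3-methylbut-2-enoate
Product: 8 tert-butyl[(1-methoxy-3-methylbuta-1,3-dien-1-yl)oxy]dimethylsilane, via lithium dienolate 7 (not isolated)
Conditions: LiN(iPr)2, THF, DMPU, −78 °C; TBSCl
Reagents that add atoms: tert-butyldimethylsilyl chloride, CC(C)(C)[Si](C)(C)Cl
Why: γ-Deprotonation of the senecioate gives the extended dienolate, and O-silylation turns it into the silyl dienol ether needed for the vinylogous Mukaiyama aldol.

Step 6
Reactants: 5 (E)-4-(TBS-oxy)-3-methylbut-2-enal; 8 silyl dienol ether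
Product: 9 methyl (2E,5S,6E)-8-(TBS-oxy)-5-hydroxy-3,7-dimethylocta-2,6-dienoate
Conditions: SiCl4, chiral binaphthyldiamine-derived bisphosphoramide (cat., antipode chosen for si-face attack), iPr2NEt (cat.), CH2Cl2, −78 °C; aq. NaHCO3
Reagents that add atoms: none
Why: In this Lewis-base-activated SiCl4 vinylogous Mukaiyama aldol the dienol ether should react through its γ-carbon to give the E-enoate, and the chiral bisphosphoramide-bound trichlorosilyl cation should direct attack to the si face of the enal (O > C10' > H), which sets C9' as S.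

Step 7
Reactants: 9 aldol product
Product: 10 methyl (2E,5S,6E)-5,8-bis(TBS-oxy)-3,7-dimethylocta-2,6-dienoate
Conditions: TBSCl, imidazole, DMF, rt
Reagents that add atoms: tert-butyldimethylsilyl chloride, CC(C)(C)[Si](C)(C)Cl
Why: Silylation of the secondary allylic alcohol protects O9' for all later organometallic steps.

Step 8
Reactants: 10 bis-silylated enoate
Product: 11 (2E,5S,6E)-5,8-bis(TBS-oxy)-3,7-dimethylocta-2,6-dien-1-ol
Conditions: iBu2AlH, CH2Cl2, −78 °C; aq. sodium potassium tartrate
Reagents that add atoms: none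
Why: Low-temperature 1,2-reduction of the enoate by the aluminium hydride should give the allylic alcohol with silyl ethers and alkene geometry intact.

Step 9
Reactants: 11 allylic alcohol
Product: 12 (2E,5S,6E)-1-bromo-5,8-bis(TBS-oxy)-3,7-dimethylocta-2,6-diene
Conditions: CBr4, PPh3, CH2Cl2, −20 → 0 °C
Reagents that add atoms: carbon tetrabromide, BrC(Br)(Br)Br
Why: The Appel reaction converts the primary allylic alcohol into the bromide by SN2 on the oxyphosphonium ion under neutral conditions, without allylic transposition.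

Step 10
Reactants: 12 allylic bromide; 13 propargyl bromide
Product: 15 (5E,8S,9E)-8,11-bis(TBS-oxy)-6,10-dimethylundeca-5,9-dien-1-yne, via 1,3-dilithiopropyne 14 (not isolated)
Conditions: 13, n-BuLi (2 equiv), TMEDA, Et2O–hexane, −78 °C; then 12, −78 °C → rt; aq. NH4Cl
Reagents that add atoms: none
Why: In this three-carbon homologation the propargylic carbon of the dilithiated propyne displaces the primary allylic bromide by SN2 (C4'–C5' bond), and protonation on work-up gives the terminal alkyne.

Step 11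
Reactants: 15 terminal alkyne
Product: 17 (2E,6E,9S,10E)-9,12-bis(TBS-oxy)-3,7,11-trimethyldodeca-2,6,10-trien-1-ol, via alkenylalane 16 (not isolated)
Conditions: Me3Al, Cp2ZrCl2 (cat.), CH2Cl2, 0 °C → rt; n-BuLi, THF, −78 °C; (CH2O)n, → rt; aq. sodium potassium tartrate
Reagents that add atoms: trimethylaluminium, C[Al](C)C (C3' methyl); paraformaldehyde, C=O as monomer (C1')
Why: Negishi zirconium-catalysed carboalumination adds methyl and aluminium syn across the alkyne with methyl on the internal carbon, and hydroxymethylation of the derived alanate with retention gives the E-trisubstituted allylic alcohol.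

Step 12
Reactants: 17 trienol
Product: 18 (2E,6E,9S,10E)-1-bromo-9,12-bis(TBS-oxy)-3,7,11-trimethyldodeca-2,6,10-triene
Conditions: CBr4, PPh3, CH2Cl2, −20 → 0 °C
Reagents that add atoms: carbon tetrabromide, BrC(Br)(Br)Br
Why: A second Appel reaction gives the allylic bromide that serves as the electrophile for the lactone enolate.

Step 13
Reactants: 19 (R)-4-methyldihydrofuran-2(3H)-one; 18 trienyl bromide
Product: 21 (3R,4R)-3-[(2E,6E,9S,10E)-9,12-bis(TBS-oxy)-3,7,11-trimethyldodeca-2,6,10-trien-1-yl]-4-methyldihydrofuran-2(3H)-one, via lactone enolate 20 (not isolated)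
Conditions: LiN(iPr)2, THF, −78 °C; 18, DMPU, −78 → −30 °C
Reagents that add atoms: none
Why: Alkylation of the lactone lithium enolate should occur anti to the β-methyl group, which sets C5 (R) trans to C6, while C6 itself comes from the lactone.

Step 14
Reactants: 21 alkylated lactone
Product: 22 (2R,3R)-4-hydroxy-N-methoxy-N,3-dimethyl-2-[the bis-TBS trienyl chain]butanamide
Conditions: Me3Al, MeNH(OMe)·HCl, CH2Cl2, 0 °C → rt; aq. sodium potassium tartrate
Reagents that add atoms: N,O-dimethylhydroxylamine hydrochloride, CNOC.Cl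
Why: Aminolysis of the lactone by the aluminium amide gives the C4 N-methoxy-N-methylamide and frees the C1 hydroxyl without touching a stereocentre.

Step 15
Reactants: 22 hydroxy amide
Product: 23 (2R,3R)-N-methoxy-N,3-dimethyl-4-oxo-2-[the bis-TBS trienyl chain]butanamide
Conditions: Dess–Martin periodinane, NaHCO3, CH2Cl2, 0 °C → rt; used without delay
Reagents that add atoms: none
Why: Buffered Dess–Martin oxidation should give the α-branched aldehyde without epimerising C6 or C5.

Step 16
Reactants: 24 cis-1,2-dimethoxyethene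
Product: 26 cis-1,2-dimethoxy-1-(trimethylsilyl)ethene, via dimethoxyvinyllithium 25 (not isolated)
Conditions: t-BuLi, THF, −78 °C; Me3SiCl
Reagents that add atoms: chlorotrimethylsilane, C[Si](C)(C)Cl
Why: α-Lithiation of the enol ether at the vinylic C–H next to oxygen, then silylation; the low temperature is meant to keep the vinyllithium, whose β-methoxy group is anti to lithium, from losing LiOMe.

Step 17
Reactants: 26 cis-1,2-dimethoxy-1-(trimethylsilyl)ethene; 23 aldehyde N-methoxy-N-methylamide
Product: 31 (1S,5R,6R)-2,3-dimethoxy-6-methyl-5-[the bis-TBS trienyl chain]-1-(TMS-oxy)cyclohex-2-en-4-one, via silylvinyllithium 27 (not isolated), via lithium alkoxide 28 (not isolated), via vinyl carbanion 29 (not isolated), via lithium hemiaminal 30 (not isolated)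
Conditions: 26 (1.3 equiv), s-BuLi (1.2 equiv), THF, −78 °C; add 23, −78 °C; HMPA, −78 → −40 °C; aq. NH4Cl, cold
Reagents that add atoms: none
Why: Proposed new method: s-BuLi removes the only vinylic hydrogen of 26, which is α to oxygen, to give the cis-dimethoxy β-silyl vinyllithium 27, which adds to the aldehyde of 23 (C1–C2 bond); on adding HMPA the C1 alkoxide 28 attacks the cis-disposed silicon, a 1,4-Brook rearrangement moves the silyl group to O1 and frees the C3 carbanion 29, and this attacks the amide carbonyl (C3–C4 bond) to give the chelated adduct 30, which becomes the ketone only on quench. The closest known reaction types are additions to aldehydes of α-alkoxyvinyllithiums made by direct lithiation of enol ethers, anion-relay sequences in which a cis-β-silyl vinyllithium or ortho-silyl aryllithium adds to an aldehyde and the alkoxide then releases the neighbouring carbanion by 1,4-silyl shift, and Parham-type cyclisations of vinyllithiums onto N-methoxy-N-methylamides. The six-membered ring closes by 6-exo-trig attack of C3 on C4, which the cis geometry of 26 allows because it places C1 and the silicon (then the carbanion) on the same side of C2=C3. The new C1 stereocentre should follow Felkin–Anh control by C6 (1S expected) and is of no consequence because C1 is oxidised in step 21; C5 and C6 are not touched. The step needs the vinyllithium to take the aldehyde before the amide, which the higher electrophilicity of the aldehyde at −78 °C and the absence of free alkyllithium (26 is kept in excess over s-BuLi and is fully metalated before 23 is added) should secure, and it needs 27 and 29 to react on faster than they lose methoxide or are protonated, which the low temperature and the intramolecular attack on a chelating amide below −40 °C should favour. Over-addition is excluded because 30 persists as the lithium chelate until the quench.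

Step 18
Reactants: 31 C4 ketone with C1 TMS ether
Product: 32 (1S,4R,5R,6R)-2,3-dimethoxy-6-methyl-5-[the bis-TBS trienyl chain]-1-(TMS-oxy)cyclohex-2-en-4-ol
Conditions: LiBH(s-Bu)3, THF, −78 °C; aq. NH4Cl, cold
Reagents that add atoms: none
Why: In this hydride reduction of a cyclic ketone the bulky trialkylborohydride should attack C4 from the face opposite the adjacent C5 side chain (equatorial attack), giving the 4,5-cis alcohol (4R).

Step 19
Reactants: 32 C4 alcohol
Product: 33 (1S,4R,5R,6R)-4-(TBS-oxy)-2,3-dimethoxy-6-methyl-5-[the bis-TBS trienyl chain]-1-(TMS-oxy)cyclohex-2-ene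
Conditions: TBSOTf, 2,6-lutidine, CH2Cl2, −78 °C
Reagents that add atoms: tert-butyldimethylsilyl trifluoromethanesulfonate, CC(C)(C)[Si](C)(C)OS(=O)(=O)C(F)(F)F
Why: Base-buffered silylation of the hindered axial alcohol at low temperature protects O4 with a group that outlasts the trimethylsilyl ether.

Step 20
Reactants: 33 mixed silyl ether
Product: 34 (1S,4R,5R,6R)-4-(TBS-oxy)-2,3-dimethoxy-6-methyl-5-[the bis-TBS trienyl chain]cyclohex-2-en-1-ol
Conditions: K2CO3 (cat.), MeOH, 0 °C
Reagents that add atoms: none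
Why: Mild basic methanolysis should cleave only the trimethylsilyl ether, since tert-butyldimethylsilyl ethers are stable to it, and it avoids acid on the allylic enol-ether system.

Step 21
Reactants: 34 C1 alcohol
Product: 35 (4R,5R,6R)-4-(TBS-oxy)-2,3-dimethoxy-6-methyl-5-[the bis-TBS trienyl chain]cyclohex-2-en-1-one
Conditions: Dess–Martin periodinane, NaHCO3, CH2Cl2, 0 °C → rt
Reagents that add atoms: none
Why: Buffered Dess–Martin oxidation of the allylic C1 carbinol gives the 2,3-dimethoxy enone, at which both C1 epimers converge, and C6, now α to the ketone, already has the more stable trans relation to C5.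

Step 22
Reactants: 35 tris-silylated enone
Product: 36 the target, (4R,5R,6R)-4-hydroxy-5-[(2E,6E,9S,10E)-9,12-dihydroxy-3,7,11-trimethyldodeca-2,6,10-trien-1-yl]-2,3-dimethoxy-6-methylcyclohex-2-en-1-one
Conditions: HF·pyridine, pyridine, THF, 0 °C → rt
Reagents that add atoms: none
Why: Buffered fluoride-mediated cleavage of the three silyl ethers should free O4, O9' and O12' under conditions the γ-hydroxy enone tolerates.

**Compound list**

1 | prenyl acetate (3-methylbut-2-en-1-yl acetate) | CC(=O)OCC=C(C)C | starting material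
2 | (E)-4-hydroxy-3-methylbut-2-en-1-yl acetate | CC(=O)OC/C=C(\C)CO | intermediate
3 | (E)-4-(TBS-oxy)-3-methylbut-2-en-1-yl acetate | CC(=O)OC/C=C(\C)CO[Si](C)(C)C(C)(C)C | intermediate
4 | (E)-4-(TBS-oxy)-3-methylbut-2-en-1-ol | OC/C=C(\C)CO[Si](C)(C)C(C)(C)C | intermediate
5 | (E)-4-(TBS-oxy)-3-methylbut-2-enal | O=C/C=C(\C)CO[Si](C)(C)C(C)(C)C | intermediate
6 | methyl 3-methylbut-2-enoate | COC(=O)C=C(C)C | starting material
7 | lithium 1-methoxy-3-methylbuta-1,3-dien-1-olate (not isolated) | [Li+].[O-]C(OC)=CC(C)=C | intermediate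
8 | tert-butyl[(1-methoxy-3-methylbuta-1,3-dien-1-yl)oxy]dimethylsilane (ketene acetal geometry not defined) | COC(=CC(C)=C)O[Si](C)(C)C(C)(C)C | intermediate
9 | methyl (2E,5S,6E)-8-(TBS-oxy)-5-hydroxy-3,7-dimethylocta-2,6-dienoate | COC(=O)/C=C(\C)C[C@H](O)/C=C(\C)CO[Si](C)(C)C(C)(C)C | intermediate
10 | methyl (2E,5S,6E)-5,8-bis(TBS-oxy)-3,7-dimethylocta-2,6-dienoate | COC(=O)/C=C(\C)C[C@H](O[Si](C)(C)C(C)(C)C)/C=C(\C)CO[Si](C)(C)C(C)(C)C | intermediate
11 | (2E,5S,6E)-5,8-bis(TBS-oxy)-3,7-dimethylocta-2,6-dien-1-ol | OC/C=C(\C)C[C@H](O[Si](C)(C)C(C)(C)C)/C=C(\C)CO[Si](C)(C)C(C)(C)C | intermediate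
12 | (2E,5S,6E)-1-bromo-5,8-bis(TBS-oxy)-3,7-dimethylocta-2,6-diene | BrC/C=C(\C)C[C@H](O[Si](C)(C)C(C)(C)C)/C=C(\C)CO[Si](C)(C)C(C)(C)C | intermediate
13 | propargyl bromide (3-bromoprop-1-yne) | C#CCBr | starting material
14 | 1,3-dilithiopropyne (not isolated) | [Li]CC#C[Li] | intermediate
15 | (5E,8S,9E)-8,11-bis(TBS-oxy)-6,10-dimethylundeca-5,9-dien-1-yne | C#CCC/C=C(\C)C[C@H](O[Si](C)(C)C(C)(C)C)/C=C(\C)CO[Si](C)(C)C(C)(C)C | intermediate
16 | (E)-alkenyldimethylalane from 15, Al on C2' and methyl on C3' (not isolated) | C[Al](C)/C=C(\C)CC/C=C(\C)C[C@H](O[Si](C)(C)C(C)(C)C)/C=C(\C)CO[Si](C)(C)C(C)(C)C | intermediate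
17 | (2E,6E,9S,10E)-9,12-bis(TBS-oxy)-3,7,11-trimethyldodeca-2,6,10-trien-1-ol | OC/C=C(\C)CC/C=C(\C)C[C@H](O[Si](C)(C)C(C)(C)C)/C=C(\C)CO[Si](C)(C)C(C)(C)C | intermediate
18 | (2E,6E,9S,10E)-1-bromo-9,12-bis(TBS-oxy)-3,7,11-trimethyldodeca-2,6,10-triene | BrC/C=C(\C)CC/C=C(\C)C[C@H](O[Si](C)(C)C(C)(C)C)/C=C(\C)CO[Si](C)(C)C(C)(C)C | intermediate
19 | (R)-4-methyldihydrofuran-2(3H)-one | O=C1C[C@@H](C)CO1 | starting material
20 | lithium enolate of 19 (not isolated) | [Li+].[O-]C1=C[C@@H](C)CO1 | intermediate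
21 | (3R,4R)-3-[(2E,6E,9S,10E)-9,12-bis(TBS-oxy)-3,7,11-trimethyldodeca-2,6,10-trien-1-yl]-4-methyldihydrofuran-2(3H)-one | O=C1[C@H](C/C=C(\C)CC/C=C(\C)C[C@H](O[Si](C)(C)C(C)(C)C)/C=C(\C)CO[Si](C)(C)C(C)(C)C)[C@@H](C)CO1 | intermediate
22 | (2R,3R)-4-hydroxy-N-methoxy-N,3-dimethyl-2-[bis-TBS trienyl chain]butanamide | CON(C)C(=O)[C@H](C/C=C(\C)CC/C=C(\C)C[C@H](O[Si](C)(C)C(C)(C)C)/C=C(\C)CO[Si](C)(C)C(C)(C)C)[C@@H](C)CO | intermediate
23 | (2R,3R)-N-methoxy-N,3-dimethyl-4-oxo-2-[bis-TBS trienyl chain]butanamide (C1 aldehyde, C4 amide) | CON(C)C(=O)[C@H](C/C=C(\C)CC/C=C(\C)C[C@H](O[Si](C)(C)C(C)(C)C)/C=C(\C)CO[Si](C)(C)C(C)(C)C)[C@@H](C)C=O | intermediate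
24 | cis-1,2-dimethoxyethene | CO/C=C\OC | starting material
25 | 1,2-dimethoxyvinyllithium, methoxy groups cis (not isolated) | CO/C([Li])=C\OC | intermediate
26 | cis-1,2-dimethoxy-1-(trimethylsilyl)ethene (methoxy groups cis) | CO/C(=C\OC)[Si](C)(C)C | intermediate
27 | [1,2-dimethoxy-2-(trimethylsilyl)vinyl]lithium, methoxy groups cis, Li cis to Si (not isolated) | CO/C([Li])=C(\OC)[Si](C)(C)C | intermediate
28 | lithium C1 alkoxide from addition of 27 to 23, C3 still silylated (not isolated) | CON(C)C(=O)[C@H](C/C=C(\C)CC/C=C(\C)C[C@H](O[Si](C)(C)C(C)(C)C)/C=C(\C)CO[Si](C)(C)C(C)(C)C)[C@@H](C)[C@@H](/C(OC)=C(/OC)[Si](C)(C)C)[O-].[Li+] | intermediate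
29 | C3 vinyllithium with O1 TMS ether, after the 1,4-silyl shift (not isolated) | CON(C)C(=O)[C@H](C/C=C(\C)CC/C=C(\C)C[C@H](O[Si](C)(C)C(C)(C)C)/C=C(\C)CO[Si](C)(C)C(C)(C)C)[C@@H](C)[C@@H](/C(OC)=C(/OC)[Li])O[Si](C)(C)C | intermediate
30 | cyclised lithium N-methoxy-N-methyl hemiaminal at C4, configuration at C4 not defined (not isolated) | COC1=C(OC)C([O-])(N(C)OC)[C@H](C/C=C(\C)CC/C=C(\C)C[C@H](O[Si](C)(C)C(C)(C)C)/C=C(\C)CO[Si](C)(C)C(C)(C)C)[C@@H](C)[C@@H]1O[Si](C)(C)C.[Li+] | intermediate
31 | (1S,5R,6R)-2,3-dimethoxy-6-methyl-5-[bis-TBS trienyl chain]-1-(TMS-oxy)cyclohex-2-en-4-one | COC1=C(OC)C(=O)[C@H](C/C=C(\C)CC/C=C(\C)C[C@H](O[Si](C)(C)C(C)(C)C)/C=C(\C)CO[Si](C)(C)C(C)(C)C)[C@@H](C)[C@@H]1O[Si](C)(C)C | intermediate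
32 | (1S,4R,5R,6R)-2,3-dimethoxy-6-methyl-5-[bis-TBS trienyl chain]-1-(TMS-oxy)cyclohex-2-en-4-ol | COC1=C(OC)[C@H](O)[C@H](C/C=C(\C)CC/C=C(\C)C[C@H](O[Si](C)(C)C(C)(C)C)/C=C(\C)CO[Si](C)(C)C(C)(C)C)[C@@H](C)[C@@H]1O[Si](C)(C)C | intermediate
33 | (1S,4R,5R,6R)-4-(TBS-oxy)-2,3-dimethoxy-6-methyl-5-[bis-TBS trienyl chain]-1-(TMS-oxy)cyclohex-2-ene | COC1=C(OC)[C@H](O[Si](C)(C)C(C)(C)C)[C@H](C/C=C(\C)CC/C=C(\C)C[C@H](O[Si](C)(C)C(C)(C)C)/C=C(\C)CO[Si](C)(C)C(C)(C)C)[C@@H](C)[C@@H]1O[Si](C)(C)C | intermediate
34 | (1S,4R,5R,6R)-4-(TBS-oxy)-2,3-dimethoxy-6-methyl-5-[bis-TBS trienyl chain]cyclohex-2-en-1-ol | COC1=C(OC)[C@H](O[Si](C)(C)C(C)(C)C)[C@H](C/C=C(\C)CC/C=C(\C)C[C@H](O[Si](C)(C)C(C)(C)C)/C=C(\C)CO[Si](C)(C)C(C)(C)C)[C@@H](C)[C@@H]1O | intermediate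
35 | (4R,5R,6R)-4-(TBS-oxy)-2,3-dimethoxy-6-methyl-5-[bis-TBS trienyl chain]cyclohex-2-en-1-one | COC1=C(OC)[C@H](O[Si](C)(C)C(C)(C)C)[C@H](C/C=C(\C)CC/C=C(\C)C[C@H](O[Si](C)(C)C(C)(C)C)/C=C(\C)CO[Si](C)(C)C(C)(C)C)[C@@H](C)C1=O | intermediate
36 | (4R,5R,6R)-4-hydroxy-5-[(2E,6E,9S,10E)-9,12-dihydroxy-3,7,11-trimethyldodeca-2,6,10-trien-1-yl]-2,3-dimethoxy-6-methylcyclohex-2-en-1-one | COC1=C(OC)[C@H](O)[C@H](C/C=C(\C)CC/C=C(\C)C[C@H](O)/C=C(\C)CO)[C@@H](C)C1=O | target

**Totals**

Total step count: 22.
Longest linear sequence: 20 steps (steps 1–4, 6–15, 17–22).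

**Steps most likely to fail**

1. Step 17 (proposed new method). The silyl shift from C3 to O1 may be too slow at the temperatures the carbanions tolerate, so that the C1 alkoxide closes onto the amide carbonyl instead (lactone formation), or the vinyl carbanions may lose methoxide before they are trapped. The fallback uses known reactions only, sets out from 26 and 23 and returns at 31. The same lithiation of 26 and aldehyde addition are run without HMPA and the alkoxide is capped in the flask with Me3SiCl, which gives the C1 silyl ether with the C3 silane intact, bis-silyl amide F1. Iododesilylation of the electron-rich vinylsilane with N-iodosuccinimide (2,6-lutidine, MeCN, 0 °C, retention expected) gives the vinyl iodide F2. Iodine–lithium exchange with t-BuLi at −100 °C, which outruns attack on the amide, followed by Parham-type cyclisation onto the N-methoxy-N-methylamide, gives 31.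

2. Step 18. Facial selectivity may be poor (attack syn to the C5 chain, giving the 4,5-trans alcohol), or conjugate reduction of the vinylogous ester may compete. The fallback sets out from 31 and returns at 32. Reduction with a small hydride (iBu2AlH, toluene, −78 °C) should favour axial attack and give the 4-epi alcohol F3, which is also the by-product of step 18, so mixtures can be funnelled the same way. Mitsunobu inversion with benzoic acid (PPh3, DIAD) then sets C4 by SN2 and gives the 4,5-cis benzoate F4. Reductive cleavage of the benzoate with iBu2AlH at −78 °C, which leaves the trimethylsilyl ether in place, gives 32.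

3. Step 6. Enantioselectivity may be insufficient with the β,β-disubstituted enal, the dienol ether may react through its α-carbon, or the E geometry may erode. The fallback sets out from 5 and returns at 10. Catalytic asymmetric propargylation of 5 (allenylboronic acid pinacol ester, chiral BINOL-derived phosphoric acid) gives the homopropargylic alcohol F5. Silylation (TBSCl, imidazole) gives the silyl ether F6. Zirconium-catalysed carboalumination (Me3Al, Cp2ZrCl2) followed by ClCO2Me builds the E-trisubstituted enoate in one operation and gives 10.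

Further compounds
F1 | step 17 | open-chain N-methoxy-N-methylamide with C1 TMS ether and C3 trimethylsilyl group (C2=C3 methoxy groups cis) | CON(C)C(=O)[C@H](C/C=C(\C)CC/C=C(\C)C[C@H](O[Si](C)(C)C(C)(C)C)/C=C(\C)CO[Si](C)(C)C(C)(C)C)[C@@H](C)[C@@H](/C(OC)=C(/OC)[Si](C)(C)C)O[Si](C)(C)C
F2 | step 17 | open-chain N-methoxy-N-methylamide with C1 TMS ether and C3 iodide (iodine cis to C1) | CON(C)C(=O)[C@H](C/C=C(\C)CC/C=C(\C)C[C@H](O[Si](C)(C)C(C)(C)C)/C=C(\C)CO[Si](C)(C)C(C)(C)C)[C@@H](C)[C@@H](/C(OC)=C(/OC)I)O[Si](C)(C)C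
F3 | step 18 | (1S,4S,5R,6R)-2,3-dimethoxy-6-methyl-5-[bis-TBS trienyl chain]-1-(TMS-oxy)cyclohex-2-en-4-ol (4-epi alcohol, OH trans to the C5 chain) | COC1=C(OC)[C@@H](O)[C@H](C/C=C(\C)CC/C=C(\C)C[C@H](O[Si](C)(C)C(C)(C)C)/C=C(\C)CO[Si](C)(C)C(C)(C)C)[C@@H](C)[C@@H]1O[Si](C)(C)C
F4 | step 18 | (1S,4R,5R,6R)-2,3-dimethoxy-6-methyl-5-[bis-TBS trienyl chain]-1-(TMS-oxy)cyclohex-2-en-4-yl benzoate (4,5-cis) | COC1=C(OC)[C@H](OC(=O)c2ccccc2)[C@H](C/C=C(\C)CC/C=C(\C)C[C@H](O[Si](C)(C)C(C)(C)C)/C=C(\C)CO[Si](C)(C)C(C)(C)C)[C@@H](C)[C@@H]1O[Si](C)(C)C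
F5 | step 6 | (4S,5E)-7-(TBS-oxy)-6-methylhept-5-en-1-yn-4-ol | C#CC[C@H](O)/C=C(\C)CO[Si](C)(C)C(C)(C)C
F6 | step 6 | (4S,5E)-4,7-bis(TBS-oxy)-6-methylhept-5-en-1-yne | C#CC[C@H](O[Si](C)(C)C(C)(C)C)/C=C(\C)CO[Si](C)(C)C(C)(C)C
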